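**Retrosynthetic overview**

1. The strategy rests on one feature: ring A (C4a, C5, C6, C7, C8, C8a) is a fully substituted, 1,3,5-trioxygenated benzene whose C4a–C8a bond is also the enol-ether alkene O1–C8a=C4a–C4(=O) of the dihydropyranone ring C. That alkene can serve as the alkene of an alkenylketene.
2. Ring A is therefore cut at C8–C8a, C5–C6, C7–C8 and C4a–C5. A dihydropyranonyl diazo ketone supplies C4a, C8a, C5 and C8 with its side chain. A prenyl-substituted siloxyalkyne supplies C6 and C7 with its oxygen. Desilylation of O7 ends the route.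
3. The diazo ketone comes from the corresponding ketone by detrifluoroacetylative diazo transfer. The ketone comes from the ring C acid chloride and a chiral alkylzinc iodide (bond between the exocyclic carbonyl and the side-chain CH2).
4. Ring C comes from ethyl (S)-3-hydroxybutanoate (anti-methylation, oxalate Claisen condensation, acid cyclodehydration). The organozinc comes from (S)-epichlorohydrin through (S)-4-propylbutyrolactone. The siloxyalkyne comes from ethyl 4-methylpent-3-enoate through its ynolate.
5. Ring order: ring C first (step 5), ring A last (step 14).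

Key step: step 14

Remark on the chemistry: di-tert-butyl oxalate replaces diethyl oxalate so that the ring C acid is freed by acid alone. The side-chain centre keeps one spatial arrangement throughout; only its CIP descriptor changes with the ranks of its neighbours (S in the iodide and the organozinc, R in the ketone, S from the diazo ketone on).

**Route**

Step 1
Reactants: 1 ethyl (S)-3-hydroxybutanoate
Product: 2 ethyl (2S,3S)-3-hydroxy-2-methylbutanoate
Conditions: LiN(iPr)2 (2.2 equiv), THF, −78 → −20 °C; MeI, DMPU, −78 → 0 °C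
Reagents that add atoms: iodomethane, CI
Why: Fráter–Seebach alkylation, in which the chelated lithium alkoxide–enolate dianion is methylated on the face away from the C3 methyl group, so that C2 should be set anti to the hydroxyl, that is (2S,3S).

Step 2
Reactants: 2 ethyl (2S,3S)-3-hydroxy-2-methylbutanoate
Product: 3 ethyl (2S,3S)-2-methyl-3-(triethylsilyloxy)butanoate
Conditions: Et3SiCl, imidazole, CH2Cl2, 0 °C → rt
Reagents that add atoms: chlorotriethylsilane, CC[Si](CC)(CC)Cl
Why: routine silylation of a secondary alcohol, giving an ether that survives the enolate steps and is labile enough to fall off under the acid of step 5.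

Step 3
Reactants: 3 ethyl (2S,3S)-2-methyl-3-(triethylsilyloxy)butanoate
Product: 5 (3S,4S)-3-methyl-4-(triethylsilyloxy)pentan-2-one, via Weinreb amide 4 (not isolated)
Conditions: MeNHOMe·HCl, iPrMgCl, THF, −20 °C; then MeMgBr, 0 °C; aq. NH4Cl
Reagents that add atoms: methylmagnesium bromide, C[Mg]Br
Why: Weinreb ketone synthesis, in which the chloromagnesium amide turns the ester into the N-methoxy-N-methylamide and the chelated adduct of MeMgBr collapses to the methyl ketone only on work-up, the weakly basic magnesium species leaving the α-centre unenolised.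

Step 4
Reactants: 5 (3S,4S)-3-methyl-4-(triethylsilyloxy)pentan-2-one; 6 di-tert-butyl oxalate
Product: 7 tert-butyl (5S,6S)-5-methyl-2,4-dioxo-6-(triethylsilyloxy)heptanoate
Conditions: LiN(SiMe3)2 (1.2 equiv), THF, −78 °C; then 6, −78 → 0 °C; aq. citric acid
Reagents that add atoms: none
Why: crossed Claisen condensation, in which the amide base removes a methyl proton faster than the tertiary C3–H and the non-enolisable oxalate acylates that enolate, the product resting as its lithium diketonate so that C5 should not epimerise.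

Step 5
Reactants: 7 tert-butyl (5S,6S)-5-methyl-2,4-dioxo-6-(triethylsilyloxy)heptanoate
Product: 8 (2S,3S)-2,3-dimethyl-4-oxo-3,4-dihydro-2H-pyran-6-carboxylic acid
Conditions: CF3CO2H, CH2Cl2, H2O (2 equiv), 0 °C → rt
Reagents that add atoms: none
Why: acid cyclodehydration of a δ-hydroxy β-diketone, in which the silyl ether is cleaved, the freed hydroxyl adds to the C2 carbonyl and water is lost to close ring C with the carbinol C–O bond intact, while the same acid cleaves the tert-butyl ester through the tert-butyl cation, so the base-sensitive pyranone never meets hydroxide.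

Step 6
Reactants: 8 (2S,3S)-2,3-dimethyl-4-oxo-3,4-dihydro-2H-pyran-6-carboxylic acid
Product: 9 (2S,3S)-2,3-dimethyl-4-oxo-3,4-dihydro-2H-pyran-6-carbonyl chloride
Conditions: (COCl)2, DMF (cat.), CH2Cl2, 0 °C → rt; evaporation, used crude
Reagents that add atoms: oxalyl chloride, ClC(=O)C(=O)Cl
Why: acid chloride formation through the chloroiminium salt of DMF, which is mild enough for the enone and the two ring stereocentres.

Step 7
Reactants: 10 (S)-epichlorohydrin; 11 diethyl malonate
Product: 12 ethyl (1R,5S)-2-oxo-3-oxabicyclo[3.1.0]hexane-1-carboxylate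
Conditions: NaOEt, EtOH, rt → reflux
Reagents that add atoms: none
Why: malonate alkylation–cyclopropanation–lactonisation cascade, in which malonate opens the epoxide at CH2, the alkoxide displaces chloride to a new epoxide, the malonate carbanion opens it by 3-exo-tet SN2 with inversion at the former epichlorohydrin carbon and the alkoxide lactonises onto the cis ester, so the (S)-centre should be carried into the (1R,5S)-bicycle.

Step 8
Reactants: 12 ethyl (1R,5S)-2-oxo-3-oxabicyclo[3.1.0]hexane-1-carboxylate
Product: 13 ethyl (4S)-2-oxo-4-propyloxolane-3-carboxylate (mixture of C3 epimers)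
Conditions: EtMgBr, CuI (cat.), THF, −30 °C; aq. NH4Cl
Reagents that add atoms: ethylmagnesium bromide, CC[Mg]Br
Why: copper-catalysed homoconjugate opening of the doubly activated cyclopropane at its CH2 carbon, which builds the propyl group without touching the C4 centre and leaves C3 as an epimer mixture that the next step removes.

Step 9
Reactants: 13 ethyl (4S)-2-oxo-4-propyloxolane-3-carboxylate
Product: 14 (4S)-4-propyloxolan-2-one
Conditions: LiCl, DMSO, H2O, 140 °C
Reagents that add atoms: none
Why: Krapcho dealkoxycarbonylation, in which chloride dealkylates the ethyl ester and the carboxylate of the β-dicarbonyl loses CO2, the C4 centre not being involved.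

Step 10
Reactants: 14 (4S)-4-propyloxolan-2-one
Product: 16 methyl (3S)-3-(iodomethyl)hexanoate, via trimethylsilyl ester 15 (not isolated)
Conditions: Me3SiI (1.3 equiv), CH2Cl2, rt; then MeOH, 0 °C → rt
Reagents that add atoms: iodotrimethylsilane, C[Si](C)(C)I; methanol, CO
Why: silyl iodide opening of a γ-lactone, in which silicon activates the carbonyl and iodide attacks the O–CH2 carbon by SN2 (not the stereocentre), after which methanol cleaves the silyl ester and the HI formed from excess reagent catalyses Fischer esterification.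

Step 11
Reactants: 16 methyl (3S)-3-(iodomethyl)hexanoate; 9 (2S,3S)-2,3-dimethyl-4-oxo-3,4-dihydro-2H-pyran-6-carbonyl chloride
Product: 18 methyl (3R)-5-[(2S,3S)-2,3-dimethyl-4-oxo-3,4-dihydro-2H-pyran-6-yl]-5-oxo-3-propylpentanoate, via alkylzinc iodide 17 (not isolated)
Conditions: 16, Zn dust (activated with BrCH2CH2Br and Me3SiCl), LiCl, THF, 30 °C; then 9, Pd(PPh3)4 (5 mol %), THF, 0 °C → rt
Reagents that add atoms: none
Why: Negishi acylation, in which zinc inserts into the primary C–I bond without touching the ester or the β-stereocentre and zerovalent palladium couples the alkylzinc iodide with the acid chloride faster than the organozinc can add to the ketone or enone of ring C.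

Step 12
Reactants: 18 methyl (3R)-5-[(2S,3S)-2,3-dimethyl-4-oxo-3,4-dihydro-2H-pyran-6-yl]-5-oxo-3-propylpentanoate
Product: 20 methyl (3S)-4-diazo-5-[(2S,3S)-2,3-dimethyl-4-oxo-3,4-dihydro-2H-pyran-6-yl]-5-oxo-3-propylpentanoate, via trifluoroacetyl ketone 19 (not isolated)
Conditions: LiN(SiMe3)2 (1.05 equiv), THF, −78 °C; CF3CO2CH2CF3, −78 °C; then MeSO2N3, Et3N, H2O (1 equiv), MeCN, rt
Reagents that add atoms: methanesulfonyl azide, CS(=O)(=O)N=[N+]=[N-]
Why: detrifluoroacetylative diazo transfer (Regitz type), in which the amide base should take a proton from the unhindered CH2 beside the exocyclic carbonyl rather than the tertiary C3–H of ring C or the less acidic ester CH2, C-trifluoroacetylation activates that carbon and the sulfonyl azide delivers N2 with loss of the trifluoroacetyl group as the N-acylsulfonamide, the adjacent side-chain centre staying untouched.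

Step 13
Reactants: 21 ethyl 4-methylpent-3-enoate
Product: 23 triisopropyl[(5-methylhex-4-en-1-yn-1-yl)oxy]silane, via lithium ynolate 22 (not isolated)
Conditions: CH2Br2, lithium 2,2,6,6-tetramethylpiperidide, THF, −78 °C; then 21; LiN(SiMe3)2, s-BuLi, −78 → 25 °C; iPr3SiCl, −78 → 25 °C
Reagents that add atoms: dibromomethane, BrCBr; chlorotriisopropylsilane, CC(C)[Si](Cl)(C(C)C)C(C)C
Why: Kowalski ester homologation stopped at the ynolate, in which LiCHBr2 adds to the ester, the derived α,α-dibromo enolate undergoes bromine–lithium exchange and 1,2-shift to the lithium ynolate, and the bulky silyl chloride silylates it on oxygen.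

Step 14
Reactants: 20 methyl (3S)-4-diazo-5-[(2S,3S)-2,3-dimethyl-4-oxo-3,4-dihydro-2H-pyran-6-yl]-5-oxo-3-propylpentanoate; 23 triisopropyl[(5-methylhex-4-en-1-yn-1-yl)oxy]silane
Product: 28 methyl (3S)-3-[(2S,3S)-5-hydroxy-2,3-dimethyl-6-(3-methylbut-2-en-1-yl)-4-oxo-7-(triisopropylsilyloxy)-3,4-dihydro-2H-chromen-8-yl]hexanoate, via alkenylketene 24 (not isolated), via cyclobutenone 25 (not isolated), via dienylketene 26 (not isolated), via cyclohexadienone 27 (not isolated)
Conditions: 23 (3 equiv), hν (254 nm, low-pressure Hg lamps, Vycor), degassed ClCH2CH2Cl, 25 °C; then 80 °C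
Reagents that add atoms: none
Why: Proposed new method: direct irradiation should expel N2 from 20 while the dihydropyranonyl carbon C8a shifts from the acyl carbon to the diazo carbon (Wolff rearrangement, C8–C8a), giving alkenylketene 24; its carbonyl carbon is attacked by the nucleophilic, prenyl-bearing carbon of 23 and the silyloxy carbon bonds to C8, so that cyclobutenone 25 forms with C5–C6 and C7–C8 in place. Ring strain then drives reversible four-electron conrotatory opening to dienylketene 26, and ring A closes by thermal six-electron disrotatory electrocyclisation of the ketene carbon onto C4a (C4a–C5) to dienone 27, which enolises to the C5 phenol of 28, hydrogen-bonded to the C4 carbonyl. The closest known reaction type is the benzannulation of α-diazo enones with siloxyalkynes through photochemical Wolff rearrangement (Danheiser benzannulation); a dihydropyranonyl migrating group combined with a secondary alkyl group on the diazo carbon has no precedent. No stereocentre is created, since C2, C3 and the side-chain centre are spectators (the ketene carbon beside the side-chain centre cannot enolise) and the sp3 carbons of 25 and 27 vanish on aromatisation. Regiochemistry needs no control beyond the polarisation of the siloxyalkyne, because C4a is the only terminus the dienylketene can reach and all six substituents arrive already placed. The selectivity that has to be won is Wolff shift over 1,2-hydride shift from the adjacent CH and over trapping of the ketene by the ester carbonyl, and it is served by unsensitised singlet excitation, the high migratory aptitude of an sp2 carbon and a three-fold excess of 23.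

Step 15
Reactants: 28 methyl (3S)-3-[(2S,3S)-5-hydroxy-2,3-dimethyl-6-(3-methylbut-2-en-1-yl)-4-oxo-7-(triisopropylsilyloxy)-3,4-dihydro-2H-chromen-8-yl]hexanoate
Product: 29 methyl (3S)-3-[(2S,3S)-5,7-dihydroxy-2,3-dimethyl-6-(3-methylbut-2-en-1-yl)-4-oxo-3,4-dihydro-2H-chromen-8-yl]hexanoate
Conditions: Bu4NF, AcOH (1:1), THF, 0 °C → rt
Reagents that add atoms: none
Why: fluoride-mediated cleavage of an aryl silyl ether at silicon, with the acetic acid buffer keeping the medium from opening ring C by β-elimination of O1 and from lactonising the freed O7 phenol onto the methyl ester.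

**Compound list**

1 | ethyl (S)-3-hydroxybutanoate | CCOC(=O)C[C@H](C)O | starting material
2 | ethyl (2S,3S)-3-hydroxy-2-methylbutanoate | CCOC(=O)[C@@H](C)[C@H](C)O | intermediate
3 | ethyl (2S,3S)-2-methyl-3-(triethylsilyloxy)butanoate | CCOC(=O)[C@@H](C)[C@H](C)O[Si](CC)(CC)CC | intermediate
4 | (2S,3S)-N-methoxy-N,2-dimethyl-3-(triethylsilyloxy)butanamide | CON(C)C(=O)[C@@H](C)[C@H](C)O[Si](CC)(CC)CC | intermediate (not isolated)
5 | (3S,4S)-3-methyl-4-(triethylsilyloxy)pentan-2-one | CC(=O)[C@@H](C)[C@H](C)O[Si](CC)(CC)CC | intermediate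
6 | di-tert-butyl oxalate | CC(C)(C)OC(=O)C(=O)OC(C)(C)C | starting material
7 | tert-butyl (5S,6S)-5-methyl-2,4-dioxo-6-(triethylsilyloxy)heptanoate | CC(C)(C)OC(=O)C(=O)CC(=O)[C@@H](C)[C@H](C)O[Si](CC)(CC)CC | intermediate
8 | (2S,3S)-2,3-dimethyl-4-oxo-3,4-dihydro-2H-pyran-6-carboxylic acid | OC(=O)C1=CC(=O)[C@@H](C)[C@H](C)O1 | intermediate
9 | (2S,3S)-2,3-dimethyl-4-oxo-3,4-dihydro-2H-pyran-6-carbonyl chloride | ClC(=O)C1=CC(=O)[C@@H](C)[C@H](C)O1 | intermediate
10 | (S)-epichlorohydrin [(S)-2-(chloromethyl)oxirane] | ClC[C@@H]1CO1 | starting material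
11 | diethyl malonate | CCOC(=O)CC(=O)OCC | starting material
12 | ethyl (1R,5S)-2-oxo-3-oxabicyclo[3.1.0]hexane-1-carboxylate | CCOC(=O)[C@@]12C[C@@H]1COC2=O | intermediate
13 | ethyl (4S)-2-oxo-4-propyloxolane-3-carboxylate (C3 epimers) | CCC[C@@H]1COC(=O)C1C(=O)OCC | intermediate
14 | (4S)-4-propyloxolan-2-one | CCC[C@H]1CC(=O)OC1 | intermediate
15 | trimethylsilyl (3S)-3-(iodomethyl)hexanoate | CCC[C@@H](CC(=O)O[Si](C)(C)C)CI | intermediate (not isolated)
16 | methyl (3S)-3-(iodomethyl)hexanoate | CCC[C@@H](CC(=O)OC)CI | intermediate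
17 | [(2S)-2-(2-methoxy-2-oxoethyl)pentyl]zinc iodide | CCC[C@@H](CC(=O)OC)C[Zn]I | intermediate (not isolated)
18 | methyl (3R)-5-[(2S,3S)-2,3-dimethyl-4-oxo-3,4-dihydro-2H-pyran-6-yl]-5-oxo-3-propylpentanoate | CCC[C@@H](CC(=O)OC)CC(=O)C1=CC(=O)[C@@H](C)[C@H](C)O1 | intermediate
19 | methyl (3S)-4-[(2S,3S)-2,3-dimethyl-4-oxo-3,4-dihydro-2H-pyran-6-carbonyl]-6,6,6-trifluoro-5-oxo-3-propylhexanoate (C4 undefined) | CCC[C@@H](CC(=O)OC)C(C(=O)C(F)(F)F)C(=O)C1=CC(=O)[C@@H](C)[C@H](C)O1 | intermediate (not isolated)
20 | methyl (3S)-4-diazo-5-[(2S,3S)-2,3-dimethyl-4-oxo-3,4-dihydro-2H-pyran-6-yl]-5-oxo-3-propylpentanoate | CCC[C@@H](CC(=O)OC)C(=[N+]=[N-])C(=O)C1=CC(=O)[C@@H](C)[C@H](C)O1 | intermediate (key-step precursor)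
21 | ethyl 4-methylpent-3-enoate | CCOC(=O)CC=C(C)C | starting material
22 | lithium 5-methylhex-4-en-1-yn-1-olate | CC(C)=CCC#C[O-].[Li+] | intermediate (not isolated)
23 | triisopropyl[(5-methylhex-4-en-1-yn-1-yl)oxy]silane | CC(C)=CCC#CO[Si](C(C)C)(C(C)C)C(C)C | intermediate (key-step precursor)
24 | methyl (3S)-3-{1-[(2S,3S)-2,3-dimethyl-4-oxo-3,4-dihydro-2H-pyran-6-yl]-2-oxoethenyl}hexanoate | CCC[C@@H](CC(=O)OC)C(=C=O)C1=CC(=O)[C@@H](C)[C@H](C)O1 | intermediate (not isolated)
25 | methyl (3S)-3-{1-[(2S,3S)-2,3-dimethyl-4-oxo-3,4-dihydro-2H-pyran-6-yl]-3-(3-methylbut-2-en-1-yl)-4-oxo-2-(triisopropylsilyloxy)cyclobut-2-en-1-yl}hexanoate (ring C1 undefined) | CCC[C@@H](CC(=O)OC)C2(C(=O)C(CC=C(C)C)=C2O[Si](C(C)C)(C(C)C)C(C)C)C1=CC(=O)[C@@H](C)[C@H](C)O1 | intermediate (not isolated)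
26 | methyl (3S)-3-{(1E)-1-[(2S,3S)-2,3-dimethyl-4-oxo-3,4-dihydro-2H-pyran-6-yl]-3-(3-methylbut-2-en-1-yl)-4-oxo-2-(triisopropylsilyloxy)buta-1,3-dien-1-yl}hexanoate (pyranonyl cis to the ketene carbon) | CCC[C@@H](CC(=O)OC)/C(=C(\O[Si](C(C)C)(C(C)C)C(C)C)C(CC=C(C)C)=C=O)C1=CC(=O)[C@@H](C)[C@H](C)O1 | intermediate (not isolated)
27 | methyl (3S)-3-[(2S,3S)-2,3-dimethyl-6-(3-methylbut-2-en-1-yl)-4,5-dioxo-7-(triisopropylsilyloxy)-3,4,4a,5-tetrahydro-2H-chromen-8-yl]hexanoate (C4a undefined) | CCC[C@@H](CC(=O)OC)C1=C2O[C@@H](C)[C@H](C)C(=O)C2C(=O)C(CC=C(C)C)=C1O[Si](C(C)C)(C(C)C)C(C)C | intermediate (not isolated)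
28 | methyl (3S)-3-[(2S,3S)-5-hydroxy-2,3-dimethyl-6-(3-methylbut-2-en-1-yl)-4-oxo-7-(triisopropylsilyloxy)-3,4-dihydro-2H-chromen-8-yl]hexanoate | CCC[C@@H](CC(=O)OC)c1c(O[Si](C(C)C)(C(C)C)C(C)C)c(CC=C(C)C)c(O)c2c1O[C@@H](C)[C@H](C)C2=O | intermediate (key-step product)
29 | methyl (3S)-3-[(2S,3S)-5,7-dihydroxy-2,3-dimethyl-6-(3-methylbut-2-en-1-yl)-4-oxo-3,4-dihydro-2H-chromen-8-yl]hexanoate | CCC[C@@H](CC(=O)OC)c1c(O)c(CC=C(C)C)c(O)c2c1O[C@@H](C)[C@H](C)C2=O | target

**Step count**

Total: 15 steps. Longest linear sequence: 10 steps (1, 2, 3, 4, 5, 6, 11, 12, 14, 15).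

**Steps most likely to fail**

Step 14 (photochemical benzannulation). The 1,2-hydride shift from the side-chain CH may outrun the Wolff shift, especially if 20 is photolysed mainly from its s-E conformer. The ester carbonyl may also trap the ketene, or the lamp may degrade the chromanone product. The fallback runs from 9 back to 29 and takes the side chain off the diazo carbon, so that the benzannulation runs on a diazomethyl enone, the substrate class on which it is established. Acid chloride 9 with Me3SiCHN2 (MeCN–THF, 0 °C) should give (2S,3S)-6-(diazoacetyl)-2,3-dimethyl-2,3-dihydro-4H-pyran-4-one F1. Irradiation of F1 with 23 (254 nm, ClCH2CH2Cl, then 80 °C) should give (2S,3S)-5-hydroxy-2,3-dimethyl-6-(3-methylbut-2-en-1-yl)-7-(triisopropylsilyloxy)-2,3-dihydro-4H-chromen-4-one F2, with hydrogen at C8. Bu4NF/AcOH should then free (2S,3S)-5,7-dihydroxy-2,3-dimethyl-6-(3-methylbut-2-en-1-yl)-2,3-dihydro-4H-chromen-4-one F3. Its only open ring position, C8, should add to (E)-hex-2-enal under iminium catalysis by (R)-2-[diphenyl(trimethylsilyloxy)methyl]pyrrolidine (PhCO2H, toluene, 0 °C). This is a Friedel–Crafts alkylation followed by hemiacetal closure through O7; the (R)-catalyst shields the face that would lead to the (R)-benzylic carbon. The product would be (2S,3S,10S)-5,8-dihydroxy-2,3-dimethyl-6-(3-methylbut-2-en-1-yl)-10-propyl-2,3,9,10-tetrahydro-4H,8H-pyrano[2,3-f]chromen-4-one F4. Ag2CO3 on Celite (toluene, 80 °C) should oxidise the lactol to (2S,3S,10S)-5-hydroxy-2,3-dimethyl-6-(3-methylbut-2-en-1-yl)-10-propyl-2,3,9,10-tetrahydro-4H,8H-pyrano[2,3-f]chromene-4,8-dione F5. Methanol with a little Et3N at rt should open this aryl ester to 29.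

Step 12 (diazo transfer). The amide base may deprotonate C3 of ring C, which would open the ring by β-elimination of O1 and erase C2 and C3. The enolate may also add to the ene-dione of a second molecule. The fallback runs from 18 back to 20 and uses no strong base. Ketone 18 is heated with tert-butoxybis(dimethylamino)methane (toluene, 60 °C). This reagent should condense only at the CH2 beside the exocyclic carbonyl, because C3 of ring C carries a single hydrogen. The product would be methyl (3S)-4-[(dimethylamino)methylidene]-5-[(2S,3S)-2,3-dimethyl-4-oxo-3,4-dihydro-2H-pyran-6-yl]-5-oxo-3-propylpentanoate F6. Methanesulfonyl azide (CH2Cl2, rt) should then add across the enamine alkene, and the triazoline should fragment to 20 and the N-sulfonyl formamidine (deformylative diazo transfer of the Regitz type).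

Step 13 (ynolate formation). LiCHBr2 may deprotonate the doubly activated α-CH2 of the β,γ-unsaturated ester instead of adding to the carbonyl, and the alkene may move into conjugation. The fallback runs from 21 back to 23 and makes the ynolate by oxidising an acetylide. iBu2AlH (CH2Cl2, −78 °C) should reduce 21 to 4-methylpent-3-enal F7. CBr4/PPh3 (CH2Cl2, 0 °C; Corey–Fuchs olefination) should give 1,1-dibromo-5-methylhexa-1,4-diene F8. n-BuLi (2.1 equiv, THF, −78 °C) should convert it into lithium 5-methylhex-4-en-1-yn-1-ide F9. LiOOtBu (from tBuOOH and LiN(SiMe3)2, −78 → 0 °C) should oxidise the acetylide to ynolate 22, and iPr3SiOTf (−78 °C) should silylate it on oxygen to 23.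

**Further compounds**

F1 | step 14 | (2S,3S)-6-(diazoacetyl)-2,3-dimethyl-2,3-dihydro-4H-pyran-4-one | [N-]=[N+]=CC(=O)C1=CC(=O)[C@@H](C)[C@H](C)O1
F2 | step 14 | (2S,3S)-5-hydroxy-2,3-dimethyl-6-(3-methylbut-2-en-1-yl)-7-(triisopropylsilyloxy)-2,3-dihydro-4H-chromen-4-one | CC(C)=CCc1c(O[Si](C(C)C)(C(C)C)C(C)C)cc2O[C@@H](C)[C@H](C)C(=O)c2c1O
F3 | step 14 | (2S,3S)-5,7-dihydroxy-2,3-dimethyl-6-(3-methylbut-2-en-1-yl)-2,3-dihydro-4H-chromen-4-one | CC(C)=CCc1c(O)cc2O[C@@H](C)[C@H](C)C(=O)c2c1O
F4 | step 14 | (2S,3S,10S)-5,8-dihydroxy-2,3-dimethyl-6-(3-methylbut-2-en-1-yl)-10-propyl-2,3,9,10-tetrahydro-4H,8H-pyrano[2,3-f]chromen-4-one (C8 undefined) | CCC[C@H]1CC(O)Oc2c1c3O[C@@H](C)[C@H](C)C(=O)c3c(O)c2CC=C(C)C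
F5 | step 14 | (2S,3S,10S)-5-hydroxy-2,3-dimethyl-6-(3-methylbut-2-en-1-yl)-10-propyl-2,3,9,10-tetrahydro-4H,8H-pyrano[2,3-f]chromene-4,8-dione | CCC[C@H]1CC(=O)Oc2c1c3O[C@@H](C)[C@H](C)C(=O)c3c(O)c2CC=C(C)C
F6 | step 12 | methyl (3S)-4-[(dimethylamino)methylidene]-5-[(2S,3S)-2,3-dimethyl-4-oxo-3,4-dihydro-2H-pyran-6-yl]-5-oxo-3-propylpentanoate (alkene geometry undefined) | CCC[C@@H](CC(=O)OC)C(=CN(C)C)C(=O)C1=CC(=O)[C@@H](C)[C@H](C)O1
F7 | step 13 | 4-methylpent-3-enal | CC(C)=CCC=O
F8 | step 13 | 1,1-dibromo-5-methylhexa-1,4-diene | CC(C)=CCC=C(Br)Br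
F9 | step 13 | lithium 5-methylhex-4-en-1-yn-1-ide | CC(C)=CCC#[C-].[Li+]
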